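The vessel is stirred and isothermal, E is dosed in at a steady rate, D starts chains, and each living end Q adds E to its chain and sheds it again.

    E + D → Q + J (k1 = 2.0 L mol⁻¹ s⁻¹)
    E + Q → J + Q, rate k2*[Q]*[E] (k2 = 92 L mol⁻¹ s⁻¹)
    J + Q → E + Q, rate k3*[Q] as long as [J] is above zero (k3 = 1.9 s⁻¹)
    E → L (k4 = 0.0011 s⁻¹)

| setting | spring | midnight |
|---|---|---|
| E | 0.050 M (fed, over 10 s) | 0.050 M (fed, over 15 s) |
| D | 1.0 mM | 1.0 mM |
| time | 50 s | 50 s |

- the average divides the monomer in chains by the number of chains begun, living and dead together
- run time (spring): 50 s

* which of the two ends with the longer chains by the average number of monomer units in a chain (chains begun, living or dead) ("neither" if they lie within 10%) (spring / midnight / neither)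
* average number of monomer units in a chain (chains begun, living or dead) at the end, spring
* average number of monomer units in a chain (chains begun, living or dead) at the end, midnight

I look for the crossing. A living end adds E at a pace that grows with [E] and, as long as [J] is above zero, sheds at a fixed pace, so the two balance at the shedding constant over the adding constant, [E] = 0.0207 M, the balance value (the usual term is equilibrium monomer concentration). The charge of 0.050 M lies above it, so I let the chains hold the difference. At that [E] D lasts 24.2 s on average and the 50 s run is twice as long, so I round up and count 1.0 mM of chains begun. I leave L out. That gives 29.3 units per chain for both flasks, with no feed time in the sum.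

The forecast says 28.4 for spring, 28.1 for midnight and neither, since "the feed time hardly matters".

The simulation gives 28.3 for spring and 28.2 for midnight, so the answer is neither, and both lie under my figure.

In spring at 50.0 s, E has a half-life of 8.0 s by turning into J, that forward step counted by itself, against 11 min by turning into L, and [E] stands at 0.0216 M, close to the balance value. Spring also holds 3.18% of the E charged as L and 5.6% of its D still unused. For the spring flask charged with 0.20 M of E, the balance value gives 179 units per chain; the simulation gives 173.

The rate constants were drawn at random within sensible limits.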